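The 21-membered ring is cut between the benzylic CH2 attached to ring B (the dihydroxylated ring) and the neighbouring chain carbon. The feature exploited is the ring B hydroxyl flanked by the ether oxygen and the chain: it is ortho to that CH2, so the phenol oxygen and the benzylic carbon can be unmasked as an ortho-quinone methide. In one operation, mild base ejects toluenesulfinate from a 2-(tosylmethyl)phenol and a tethered bis(phenylsulfonyl)methyl carbanion adds to the exocyclic methylene, forming the C–C bond and the macrocycle. The precursor is the open-chain diaryl ether bearing that tosylmethylphenol on ring B and a 13,13-bis(phenylsulfonyl)tridecyl chain on ring A, the other two phenols being methyl ethers.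

Key step: step 12

Remark: compound 5 is drawn as the Z alkene expected to predominate; any E isomer converges on 6 in step 3, so the mixture would be carried forward.

Step 1
Reactants: 1 11-bromoundecan-1-ol
Product: 2 (11-hydroxyundecyl)triphenylphosphonium bromide
Conditions: PPh3, MeCN, reflux
Reagents that add atoms: triphenylphosphine, c1ccc(cc1)P(c1ccccc1)c1ccccc1
Why: Quaternization of a phosphine by a primary alkyl bromide (SN2 phosphonium salt formation) is routine and the free hydroxyl does not interfere.

Step 2
Reactants: 2 (11-hydroxyundecyl)triphenylphosphonium bromide; 3 3,5-dimethoxybenzaldehyde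
Product: 5 (Z)-12-(3,5-dimethoxyphenyl)dodec-11-en-1-ol, via ylide alkoxide 4 (not isolated)
Conditions: NaN(SiMe3)2 (2.2 equiv), THF, 0 °C; then 3, 0 °C to rt; H2O quench
Reagents that add atoms: none
Why: Wittig olefination of a non-enolizable aromatic aldehyde with a non-stabilized ylide is reliable when a second equivalent of base masks the hydroxyl as its alkoxide, and the alkene geometry is irrelevant because the double bond is hydrogenated next.

Step 3
Reactants: 5 (Z)-12-(3,5-dimethoxyphenyl)dodec-11-en-1-ol
Product: 6 12-(3,5-dimethoxyphenyl)dodecan-1-ol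
Conditions: H2 (1 atm), 10% Pd/C, EtOAc, rt
Reagents that add atoms: none
Why: Heterogeneous catalytic hydrogenation saturates the styrenyl double bond and leaves the aryl methyl ethers and the primary alcohol untouched.

Step 4
Reactants: 6 12-(3,5-dimethoxyphenyl)dodecan-1-ol
Product: 7 3-(12-hydroxydodecyl)-5-methoxyphenol
Conditions: NaSEt, DMF, 140 °C; then dilute HCl
Reagents that add atoms: none
Why: Thiolate-mediated SN2 demethylation of an aryl methyl ether should stop after one ether on a 5-alkylresorcinol dimethyl ether, because the phenoxide formed deactivates the ring toward loss of the second methyl group.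

Step 5
Reactants: 8 3-bromo-2-hydroxy-5-methoxybenzaldehyde
Product: 9 2-(benzyloxy)-3-bromo-5-methoxybenzaldehyde
Conditions: BnBr, K2CO3, DMF, 50 °C
Reagents that add atoms: benzyl bromide, BrCc1ccccc1
Why: Williamson etherification of the salicylaldehyde phenoxide installs a benzyl group that blocks this phenol during copper catalysis and later base treatment and can be removed under neutral conditions.

Step 6
Reactants: 7 3-(12-hydroxydodecyl)-5-methoxyphenol; 9 2-(benzyloxy)-3-bromo-5-methoxybenzaldehyde
Product: 10 2-(benzyloxy)-3-[3-(12-hydroxydodecyl)-5-methoxyphenoxy]-5-methoxybenzaldehyde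
Conditions: copper iodide (CuI, 10 mol %), picolinic acid (20 mol %), K3PO4, DMSO, 90 °C
Reagents that add atoms: none
Why: Ullmann-type copper-catalysed diaryl ether synthesis with picolinic acid as ligand couples phenols with ortho-substituted electron-rich aryl bromides, tolerates aldehydes and arylates the phenoxide far faster than the neutral aliphatic alcohol, and running it before the acidic bis-sulfone is installed keeps that group away from copper and base.

Step 7
Reactants: 10 2-(benzyloxy)-3-[3-(12-hydroxydodecyl)-5-methoxyphenoxy]-5-methoxybenzaldehyde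
Product: 11 12-{3-[2-(benzyloxy)-3-(hydroxymethyl)-5-methoxyphenoxy]-5-methoxyphenyl}dodecan-1-ol
Conditions: NaBH4, THF–MeOH, 0 °C
Reagents that add atoms: none
Why: Borohydride reduction of an aromatic aldehyde to the benzylic alcohol is chemoselective and leaves all ether linkages intact.

Step 8
Reactants: 11 12-{3-[2-(benzyloxy)-3-(hydroxymethyl)-5-methoxyphenoxy]-5-methoxyphenyl}dodecan-1-ol
Product: 12 2-(benzyloxy)-1-(bromomethyl)-3-[3-(12-bromododecyl)-5-methoxyphenoxy]-5-methoxybenzene
Conditions: CBr4, PPh3, CH2Cl2, 0 °C to rt
Reagents that add atoms: carbon tetrabromide, BrC(Br)(Br)Br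
Why: The Appel reaction converts both the benzylic and the primary aliphatic alcohol into bromides under neutral conditions that the benzyl and aryl ethers tolerate.

Step 9
Reactants: 12 2-(benzyloxy)-1-(bromomethyl)-3-[3-(12-bromododecyl)-5-methoxyphenoxy]-5-methoxybenzene
Product: 13 2-(benzyloxy)-1-[3-(12-bromododecyl)-5-methoxyphenoxy]-5-methoxy-3-(tosylmethyl)benzene
Conditions: p-TolSO2Na (1.05 equiv), DMF, 0 °C to rt
Reagents that add atoms: sodium p-toluenesulfinate, [Na+].[O-]S(=O)c1ccc(C)cc1
Why: SN2 S-alkylation of a sulfinate salt is much faster at a benzylic bromide than at an unactivated primary alkyl bromide, so one equivalent at or below room temperature should give the benzylic sulfone and keep the chain bromide.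

Step 10
Reactants: 13 2-(benzyloxy)-1-[3-(12-bromododecyl)-5-methoxyphenoxy]-5-methoxy-3-(tosylmethyl)benzene; 14 bis(phenylsulfonyl)methane
Product: 15 2-(benzyloxy)-1-{3-[13,13-bis(phenylsulfonyl)tridecyl]-5-methoxyphenoxy}-5-methoxy-3-(tosylmethyl)benzene
Conditions: 14 (3 equiv), K2CO3, NaI (cat.), DMF, 70 °C
Reagents that add atoms: none
Why: Malonate-type C-alkylation of the doubly stabilized bis(phenylsulfonyl)methyl carbanion with a primary bromide under iodide catalysis is standard, excess nucleophile suppresses dialkylation, and with the phenol still benzylated the tosylmethyl group can neither ionize to a quinone methide nor be deprotonated.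

Step 11
Reactants: 15 2-(benzyloxy)-1-{3-[13,13-bis(phenylsulfonyl)tridecyl]-5-methoxyphenoxy}-5-methoxy-3-(tosylmethyl)benzene
Product: 16 2-{3-[13,13-bis(phenylsulfonyl)tridecyl]-5-methoxyphenoxy}-4-methoxy-6-(tosylmethyl)phenol
Conditions: H2 (1 atm), 10% Pd/C, EtOAc–EtOH, rt
Reagents that add atoms: none
Why: Hydrogenolysis of the aryl benzyl ether over palladium frees the phenol under neutral conditions, which the base-labile 2-(tosylmethyl)phenol requires, while sulfones and the diaryl ether are inert.

Step 12
Reactants: 16 2-{3-[13,13-bis(phenylsulfonyl)tridecyl]-5-methoxyphenoxy}-4-methoxy-6-(tosylmethyl)phenol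
Product: 18 macrocyclic bis-sulfone (21-membered diaryl ether; C(SO2Ph)2 next to the ring B benzylic CH2; ring B flanked phenol free; two methyl ethers), via ortho-quinone methide carbanion 17 (not isolated)
Conditions: Cs2CO3 (4 equiv), MeCN, 50 °C, syringe-pump addition of 16 (about 1 mM final); then aq. NH4Cl
Reagents that add atoms: none
Why: Proposed new method: deprotonation of the phenol triggers E1cB loss of toluenesulfinate to give ortho-quinone methide 17, whose exocyclic methylene is attacked in a 1,4 sense by the tethered bis(phenylsulfonyl)methyl carbanion (already present, since this C–H is more acidic than the phenol), and rearomatization to the phenoxide drives the C–C bond formation. The closest known reaction type is base-induced generation of ortho-quinone methides from 2-(arylsulfonylmethyl)phenols with intermolecular Michael trapping by stabilized carbon nucleophiles such as malonates and 1,3-dicarbonyls; closing a large ring this way is the untested part. The ring closes in a 21-endo-trig mode, as both carbons of the reacting C=CH2 unit end up in the macrocycle. No stereocenter is created. The step needs intramolecular C-alkylation to outrun quinone methide dimerization and intermolecular O- or C-attack. Slow addition into dilute base, the low standing concentration of quinone methide kept by reversible sulfinate re-addition (which only regenerates 16), and the soft doubly stabilized carbanion should secure this.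

Step 13
Reactants: 18 macrocyclic bis-sulfone
Product: 20 desulfonylated macrocycle (ring B flanked phenol free; two methyl ethers), via monosulfone 19 (not isolated)
Conditions: Mg turnings (excess), MeOH–THF, rt to 50 °C; then aq. NH4Cl
Reagents that add atoms: none
Why: Reductive desulfonylation with magnesium in methanol (electron transfer to the sulfone, C–S cleavage, protonation) removes both phenylsulfonyl groups of a geminal bis-sulfone one after the other and leaves aryl ethers intact.

Step 14
Reactants: 20 desulfonylated macrocycle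
Product: 21 target CNP0393720.0
Conditions: BBr3, CH2Cl2, −78 °C to rt; then H2O
Reagents that add atoms: none
Why: Lewis acid-mediated cleavage of aryl methyl ethers with BBr3 should free both remaining phenols, while the diaryl ether, which has no alkyl carbon open to bromide attack, survives.

Compound list
1 | 11-bromoundecan-1-ol | OCCCCCCCCCCCBr | starting material
2 | (11-hydroxyundecyl)triphenylphosphonium bromide | [Br-].OCCCCCCCCCCC[P+](c1ccccc1)(c1ccccc1)c1ccccc1 | intermediate
3 | 3,5-dimethoxybenzaldehyde | COc1cc(C=O)cc(OC)c1 | starting material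
4 | sodium 11-(triphenylphosphoranylidene)undecan-1-olate (ylide alkoxide, not isolated) | [Na+].[O-]CCCCCCCCCCC=P(c1ccccc1)(c1ccccc1)c1ccccc1 | intermediate
5 | (Z)-12-(3,5-dimethoxyphenyl)dodec-11-en-1-ol | COc1cc(/C=C\CCCCCCCCCCO)cc(OC)c1 | intermediate
6 | 12-(3,5-dimethoxyphenyl)dodecan-1-ol | COc1cc(CCCCCCCCCCCCO)cc(OC)c1 | intermediate
7 | 3-(12-hydroxydodecyl)-5-methoxyphenol | COc1cc(O)cc(CCCCCCCCCCCCO)c1 | intermediate
8 | 3-bromo-2-hydroxy-5-methoxybenzaldehyde | COc1cc(Br)c(O)c(C=O)c1 | starting material
9 | 2-(benzyloxy)-3-bromo-5-methoxybenzaldehyde | COc1cc(Br)c(OCc2ccccc2)c(C=O)c1 | intermediate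
10 | 2-(benzyloxy)-3-[3-(12-hydroxydodecyl)-5-methoxyphenoxy]-5-methoxybenzaldehyde | COc1cc(CCCCCCCCCCCCO)cc(Oc2cc(OC)cc(C=O)c2OCc3ccccc3)c1 | intermediate
11 | 12-{3-[2-(benzyloxy)-3-(hydroxymethyl)-5-methoxyphenoxy]-5-methoxyphenyl}dodecan-1-ol | COc1cc(CCCCCCCCCCCCO)cc(Oc2cc(OC)cc(CO)c2OCc3ccccc3)c1 | intermediate
12 | 2-(benzyloxy)-1-(bromomethyl)-3-[3-(12-bromododecyl)-5-methoxyphenoxy]-5-methoxybenzene | COc1cc(CCCCCCCCCCCCBr)cc(Oc2cc(OC)cc(CBr)c2OCc3ccccc3)c1 | intermediate
13 | 2-(benzyloxy)-1-[3-(12-bromododecyl)-5-methoxyphenoxy]-5-methoxy-3-(tosylmethyl)benzene | COc1cc(CCCCCCCCCCCCBr)cc(Oc2cc(OC)cc(CS(=O)(=O)c3ccc(C)cc3)c2OCc3ccccc3)c1 | intermediate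
14 | bis(phenylsulfonyl)methane | O=S(=O)(CS(=O)(=O)c1ccccc1)c1ccccc1 | starting material
15 | 2-(benzyloxy)-1-{3-[13,13-bis(phenylsulfonyl)tridecyl]-5-methoxyphenoxy}-5-methoxy-3-(tosylmethyl)benzene | COc1cc(CCCCCCCCCCCCC(S(=O)(=O)c2ccccc2)S(=O)(=O)c2ccccc2)cc(Oc2cc(OC)cc(CS(=O)(=O)c3ccc(C)cc3)c2OCc3ccccc3)c1 | intermediate
16 | 2-{3-[13,13-bis(phenylsulfonyl)tridecyl]-5-methoxyphenoxy}-4-methoxy-6-(tosylmethyl)phenol (key-step precursor) | COc1cc(CCCCCCCCCCCCC(S(=O)(=O)c2ccccc2)S(=O)(=O)c2ccccc2)cc(Oc2cc(OC)cc(CS(=O)(=O)c3ccc(C)cc3)c2O)c1 | intermediate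
17 | cesium salt of the ortho-quinone methide carbanion: 2-{3-[13,13-bis(phenylsulfonyl)tridecyl]-5-methoxyphenoxy}-4-methoxy-6-methylidenecyclohexa-2,4-dien-1-one deprotonated at the bis-sulfonyl carbon (not isolated) | COc1cc(CCCCCCCCCCCC[C-](S(=O)(=O)c2ccccc2)S(=O)(=O)c2ccccc2)cc(OC2=CC(OC)=CC(=C)C2=O)c1.[Cs+] | intermediate
18 | macrocyclic bis-sulfone: 21-membered diaryl ether, two phenylsulfonyl groups on the chain carbon next to the ring B benzylic CH2, ring B flanked phenol free, ring A and ring B each carrying one methoxy group (key-step product) | COc1cc2cc(c1)Oc1cc(OC)cc(c1O)CC(S(=O)(=O)c3ccccc3)(S(=O)(=O)c3ccccc3)CCCCCCCCCCCC2 | intermediate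
19 | macrocyclic monosulfone, racemic at the sulfonyl-bearing carbon (not isolated) | COc1cc2cc(c1)Oc1cc(OC)cc(c1O)CC(S(=O)(=O)c3ccccc3)CCCCCCCCCCCC2 | intermediate
20 | desulfonylated macrocycle: di-O-methyl ether of the target with the ring B flanked phenol free | COc1cc2cc(c1)Oc1cc(OC)cc(c1O)CCCCCCCCCCCCCC2 | intermediate
21 | CNP0393720.0 (macrocyclic triphenol, no stereocenters) | Oc1cc2cc(c1)Oc1cc(O)cc(c1O)CCCCCCCCCCCCCC2 | target

Total step count: 14. Longest linear sequence: 13 steps (steps 1–4 and 6–14); step 5 is a one-step side branch.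

Steps most likely to fail

1. Step 12 (bears the proposed new method). The quinone methide may be consumed by dimerization, by oligomerization through intermolecular phenoxide or carbanion attack, or by adventitious water before the hindered tertiary carbanion reaches it across a 21-membered transition state. The fallback uses known chemistry and closes a different bond. It sets out from dibromide 12: alkylation of excess 14 (K2CO3, DMF, 0 °C to rt) should occur selectively at the benzylic bromide and give 2-(benzyloxy)-1-[2,2-bis(phenylsulfonyl)ethyl]-3-[3-(12-bromododecyl)-5-methoxyphenoxy]-5-methoxybenzene F1. Intramolecular alkylation of its bis-sulfonyl carbanion by the primary bromide under high dilution (Cs2CO3, NaI, DMF, 70 °C, slow addition), a malonate-type macrocyclization, should give the O-benzyl ether of the macrocyclic bis-sulfone F2. Hydrogenolysis (H2, Pd/C, EtOAc) then returns to the route at 18.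

2. Step 6. Oxidative addition at the ortho-substituted, electron-rich bromide may be slow, so that hydrodebromination, degradation of the aldehyde in hot basic DMSO or arylation of the aliphatic hydroxyl compete. The fallback reverses the roles of the partners and sets out from 9: Miyaura borylation (B2pin2, PdCl2(dppf), KOAc, dioxane, 90 °C) should give 2-(benzyloxy)-5-methoxy-3-(4,4,5,5-tetramethyl-1,3,2-dioxaborolan-2-yl)benzaldehyde F3. Oxidative removal of pinacol (NaIO4, NH4OAc, acetone–water) should give [2-(benzyloxy)-3-formyl-5-methoxyphenyl]boronic acid F4. Chan–Lam coupling of F4 with phenol 7 (Cu(OAc)2, pyridine, 4 Å molecular sieves, air, CH2Cl2, rt), an oxidative copper coupling at ambient temperature, returns to the route at 10.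

3. Step 13. In the basic magnesium methoxide medium the ring B phenoxide may expel the bis-sulfonyl carbanion in a retro-Michael sense and reopen the macrocycle before the first C–S bond is reduced, or reduction may stall after loss of one sulfonyl group. The fallback sets out from 18: O-methylation (MeI, K2CO3, acetone, rt) should give the tri-O-methyl macrocyclic bis-sulfone F5, which can no longer form a quinone methide. Reductive desulfonylation (Mg, MeOH; SmI2 with HMPA in THF if the second cleavage stalls) should give the tri-O-methyl macrocycle F6. BBr3 (CH2Cl2, −78 °C to rt) then cleaves all three methyl ethers and the fallback rejoins the route at target 21.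

Further compounds
F1 | step 12 | 2-(benzyloxy)-1-[2,2-bis(phenylsulfonyl)ethyl]-3-[3-(12-bromododecyl)-5-methoxyphenoxy]-5-methoxybenzene | COc1cc(CCCCCCCCCCCCBr)cc(Oc2cc(OC)cc(CC(S(=O)(=O)c3ccccc3)S(=O)(=O)c3ccccc3)c2OCc3ccccc3)c1
F2 | step 12 | O-benzyl ether of macrocyclic bis-sulfone 18 | COc1cc2cc(c1)Oc1cc(OC)cc(c1OCc3ccccc3)CC(S(=O)(=O)c3ccccc3)(S(=O)(=O)c3ccccc3)CCCCCCCCCCCC2
F3 | step 6 | 2-(benzyloxy)-5-methoxy-3-(4,4,5,5-tetramethyl-1,3,2-dioxaborolan-2-yl)benzaldehyde | COc1cc(B2OC(C)(C)C(C)(C)O2)c(OCc2ccccc2)c(C=O)c1
F4 | step 6 | [2-(benzyloxy)-3-formyl-5-methoxyphenyl]boronic acid | COc1cc(B(O)O)c(OCc2ccccc2)c(C=O)c1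
F5 | step 13 | tri-O-methyl macrocyclic bis-sulfone (O-methyl ether of 18) | COc1cc2cc(c1)Oc1cc(OC)cc(c1OC)CC(S(=O)(=O)c3ccccc3)(S(=O)(=O)c3ccccc3)CCCCCCCCCCCC2
F6 | step 13 | tri-O-methyl macrocycle (O-methyl ether of 20) | COc1cc2cc(c1)Oc1cc(OC)cc(c1OC)CCCCCCCCCCCCCC2
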